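## The problem

Target 30 is a germacranolide. A ten-membered carbocycle (C1–C10) is fused across C6–C7 to a butenolide whose tetrasubstituted C7=C11 double bond carries the acetoxymethyl carbon C13. The ring bears a trans-epoxide at C1–C10, a cis-epoxide at C4–C5 and an (S)-2-methylglycidate on the C8 oxygen. There are six ring stereocentres (C1, C4, C5, C6, C8, C10) and one in the ester. C4 and C5 can be set together on an acyclic allylic alcohol and can then direct C6 next door. C8 is cut off from that triad by the sp2 carbon C7 and needs its own control element. C1 and C10 are remote from everything and must be set in or after the ring-forming event. Three features are fragile: both epoxides are acid-labile; the C6 hydrogen is the gamma position of the butenolide and sits next to the epoxide carbon C5, so base can open the epoxide by elimination; and the C13 allylic acetate and the alpha,beta-epoxy ester would not survive a one-electron reductant. The handle for ring closure is the 1,10-epoxide: it places oxygen on both C1 and C10, the pattern of a pinacol between a C1 aldehyde and a C10 methyl ketone. Neither carbonyl has a stereocentre at its alpha carbon, so both can be unveiled late without epimerisation.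

## Retrosynthesis

Germacrane numbering is used throughout (C11–C13 are the lactone carbons, C14 is the methyl on C10, C15 the methyl on C4).

**Ester groups.** The C8–O acyl bond and the C13–O acetyl bond of 30 are cut first, giving monoacetate 26, potassium (S)-2-methylglycidate 28 and, one step further back, diol 25. Both esters are reducible by SmI2 (the acetate is allylic to the enoate, the glycidate is an alpha,beta-epoxy ester), so they cannot precede the ring closure. The forward steps are a selective acetylation of the primary C13 hydroxyl and a Yamaguchi acylation of C8. Diol 25 comes from bis-silyl ether 24.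

**1,10-Epoxide.** The C1–O bond of the epoxide in 24 is cut to give syn-diol 22, by way of C1 mesylate 23. Closure by the tertiary C10 alkoxide inverts C1, so the syn (ring-cis) diol gives the trans-epoxide. Epoxidation of a 1(10)-olefin would serve equally well but would not use the oxygen atoms that the ring closure already delivers.

**C1–C10 (key cut).** Cutting C1–C10 of 22 opens the ten-membered ring to keto aldehyde 21. This removes the only ring and two stereocentres in one operation. The forward reaction asks SmI2 to reduce the aldehyde and not the butenolide, to close a ten-membered ring, and to deliver the two oxygens syn.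

**The two carbonyls.** The C1 aldehyde and the C10 ketone of 21 are traced to the trisubstituted and the 1,1-disubstituted olefins of 20. One ozonolysis unveils both immediately before use, so the beta-silyloxy ketone and the gamma,delta-epoxy aldehyde never meet base.

**Butenolide.** The C7=C11 bond and the lactone C–O bond of 20 are cut by an intramolecular Horner–Wadsworth–Emmons disconnection to ketone 19. Ketone 19 comes from dithiane 18, which is the ester of alcohol 13 with phosphonate acid 17. The acid brings C11, C12 and C13 with C13 already at the right oxidation level; it is made from benzyl diethylphosphonoacetate 14 and the chloromethyl silyl ether 15 through 16.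

**C8–C9 and the C8 stereocentre.** C7 must be a masked ketone flanked by oxygen on both C6 and C8. A C7 carbanion with an oxygen-bearing C8 beside it would expel that oxygen. C8 is therefore carried as a carbonyl carbon: 13 is traced through 12 and 11 to aldehyde 8, with the C8–C9 bond cut. The forward step is a reagent-controlled methallylboration with borane 10 (from Grignard reagent 9). It sets C8 and brings in C9, C10 and C14 as the masked methyl ketone. The two oxygens differ automatically: C6–O is a temporary triethylsilyl ether, C8–O becomes the lasting tert-butyldimethylsilyl ether.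

**C6–C7.** Aldehyde 8 comes from ester 7, and the C6–C7 bond of 7 is cut to epoxy aldehyde 3 and ethyl 1,3-dithiane-2-carboxylate 4. The enolate of 4 (5) is a stabilised glyoxylate anion equivalent with no beta leaving group. The forward aldol must add to the aldehyde face dictated by the epoxide (Felkin–Anh).

**C1–C6 fragment.** Epoxy aldehyde 3 comes from epoxy alcohol 2 and this from nerol 1 by Sharpless epoxidation. Nerol supplies C1–C6 and C15 with the Z-olefin that becomes the cis-epoxide, and its remote olefin is the C1 aldehyde mask.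

## Roads not taken

**Alternative 1:** Cut C2–C3, C6–C7 and C8–C9 at once. Forward, Ni(cod)2 (zerovalent nickel) with a phosphine would join two molecules of isoprene A2 and the silylated ethynyl carbinol A3 in a [4+4+2] cycloaddition to the cyclodecatriene A1.
- Merits: three C–C bonds and the ring form in one step from commodity dienes. No chosen-route sequence matches this economy for the bare skeleton.
- Weak points: both isoprenes must be oriented head-to-tail against competing diene dimerisation and trimerisation. A1 is achiral, so all six ring stereocentres, both epoxides, the C6 and C8 oxygens and the butenolide would have to be installed on a flexible triene with three similar olefins.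
- Comparison: the chosen plan is longer to the ring, but four stereocentres and the full oxidation pattern are in place before closure, each from a reaction with a clear control element.

**Alternative 2:** Cut C6–C7 and reconnect O–C13. Forward, deprotonation at C6 of the thirteen-membered diallyl ether A5 (n-BuLi, low temperature) would trigger a [2,3]-Wittig shift that contracts the ring to carbocycle A4.
- Merits: the medium ring arises by contraction of an easily closed large ring, which is better precedented for ten-membered carbocycles than a pinacol closure. The shift sets C6 and C7 relative to each other.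
- Weak points: deprotonation must choose C6 over the equally allylic C13. A4 has C7 as an sp3 carbon with an isopropenyl group, so C12 and C13 must both be oxidised and the double bond moved to 7(11). Two ring olefins must then be epoxidised with different facial demands.
- Comparison: ring formation is safer there; the chosen plan answers with a butenolide that is complete before the ring closes and an end-game with no allylic oxidations.

**Alternative 3:** Cut C6–C7, C11–C12 and C12–O. Forward, Mo(CO)6 (zerovalent molybdenum) with DMSO under CO would join the alkyne, the C6 aldehyde and CO of yne-aldehyde A7 in a hetero-Pauson–Khand reaction to A6, closing the carbocycle and the butenolide together.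
- Merits: the most convergent of the four; C8 and C13 oxygens are in place, and only the 1,10-epoxidation and the acylations remain after closure. On paper it is shorter than the chosen route.
- Weak points: the intramolecular hetero-Pauson–Khand reaction is established for five- and six-membered fused rings; a ten-membered ring is a different substrate class. The 1,10-epoxide must then come from a face-selective epoxidation of the macrocyclic olefin.
- Comparison: the chosen plan gives up some convergence for a ring closure of a known type, and obtains the epoxide oxygens from the closure itself.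

Key step: step 14

Assumption: compounds 4, 9, 14, 15 and 27 and (−)-Ipc2BOMe of the (+)-alpha-pinene series are taken as commercial; the few percent of the minor enantiomer of 2 should be removed as a diastereomer after the reagent-controlled step 5.

## Route

Step 1
Reactants: 1 nerol
Product: 2 (2S,3R)-2,3-epoxynerol
Conditions: Ti(OiPr)4 (cat.), L-(+)-diethyl tartrate (cat.), t-BuOOH, 4 Å sieves, CH2Cl2, −20 °C
Reagents that add atoms: tert-butyl hydroperoxide CC(C)(C)OO
Why: Sharpless asymmetric epoxidation; the titanium tartrate complex epoxidises only the allylic olefin and, with the L-(+)-tartrate, delivers oxygen to the face that gives C4 (R) and C5 (S), while the remote trisubstituted olefin stays as the later C1 aldehyde mask.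

Step 2
Reactants: 2 (2S,3R)-2,3-epoxynerol
Product: 3 (2R,3R)-3-methyl-3-(4-methylpent-3-enyl)oxirane-2-carbaldehyde
Conditions: TEMPO (cat.), PhI(OAc)2, CH2Cl2, rt
Reagents that add atoms: none
Why: TEMPO/PhI(OAc)2 oxidation of a primary alcohol stops at the aldehyde under neutral conditions, so the epoxide, the olefin and C5 are untouched (the descriptor at C5 changes by priority only); the aldehyde is used crude.

Step 3
Reactants: 3 (2R,3R)-3-methyl-3-(4-methylpent-3-enyl)oxirane-2-carbaldehyde; 4 ethyl 1,3-dithiane-2-carboxylate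
Product: 7 ethyl 2-[(R)-[(2S,3R)-3-methyl-3-(4-methylpent-3-enyl)oxiran-2-yl](triethylsilyloxy)methyl]-1,3-dithiane-2-carboxylate, via lithium enolate 5 (not isolated), via lithium aldolate 6 (not isolated)
Conditions: LiN(iPr)2 (LDA), THF, −78 °C; then 3, −78 °C; then Et3SiOTf, −78 °C
Reagents that add atoms: triethylsilyl trifluoromethanesulfonate CC[Si](CC)(CC)OS(=O)(=O)C(F)(F)F
Why: Aldol addition of a 2-carboalkoxy-1,3-dithiane enolate (a glyoxylate anion equivalent with no beta leaving group) to an alpha,beta-epoxy aldehyde; Felkin–Anh attack anti to the epoxide C–O bond and past the C5 hydrogen should set C6 (R at this stage, the configuration the lactone needs), and silylation of the aldolate in the same flask blocks retro-aldol cleavage.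

Step 4
Reactants: 7 ethyl 2-[(R)-[(2S,3R)-3-methyl-3-(4-methylpent-3-enyl)oxiran-2-yl](triethylsilyloxy)methyl]-1,3-dithiane-2-carboxylate
Product: 8 2-[(R)-[(2S,3R)-3-methyl-3-(4-methylpent-3-enyl)oxiran-2-yl](triethylsilyloxy)methyl]-1,3-dithiane-2-carbaldehyde
Conditions: iBu2AlH (DIBAL-H), toluene, −78 °C; Rochelle salt
Reagents that add atoms: none
Why: DIBAL-H half-reduction of an ester whose quaternary alpha carbon and sulfur atoms hold the tetrahedral aluminium hemiacetal until work-up; epoxide, silyl ether and olefin are inert at this temperature.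

Step 5
Reactants: 8 2-[(R)-[(2S,3R)-3-methyl-3-(4-methylpent-3-enyl)oxiran-2-yl](triethylsilyloxy)methyl]-1,3-dithiane-2-carbaldehyde; 9 2-methylallylmagnesium chloride
Product: 11 (1S)-3-methyl-1-[2-[(R)-[(2S,3R)-3-methyl-3-(4-methylpent-3-enyl)oxiran-2-yl](triethylsilyloxy)methyl]-1,3-dithian-2-yl]but-3-en-1-ol, via methallyl borane 10 (not isolated)
Conditions: (−)-Ipc2BOMe, 9, Et2O, −78 °C → rt; then 8, −78 °C; ethanolamine
Reagents that add atoms: none
Why: Brown methallylboration through a chair transition state; the isopinocampheyl groups of the (+)-alpha-pinene series direct the 2-methylallyl group to the si face of the non-enolisable aldehyde, which should give C8 (S) under reagent control, and the amine work-up avoids peroxide and so spares the dithiane.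

Step 6
Reactants: 11 (1S)-3-methyl-1-[2-[(R)-[(2S,3R)-3-methyl-3-(4-methylpent-3-enyl)oxiran-2-yl](triethylsilyloxy)methyl]-1,3-dithian-2-yl]but-3-en-1-ol
Product: 12 tert-butyldimethylsilyl ether of 11 at the C8 oxygen
Conditions: t-BuMe2SiOTf, 2,6-lutidine, CH2Cl2, −78 → −20 °C
Reagents that add atoms: tert-butyldimethylsilyl trifluoromethanesulfonate CC(C)(C)[Si](C)(C)OS(=O)(=O)C(F)(F)F
Why: Silylation of a hindered secondary alcohol with a silyl triflate and a hindered pyridine base; the low temperature keeps the Lewis-acidic triflate from opening the trisubstituted epoxide.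

Step 7
Reactants: 12 tert-butyldimethylsilyl ether of 11 at the C8 oxygen
Product: 13 (R)-[2-[(1S)-1-(tert-butyldimethylsilyloxy)-3-methylbut-3-enyl]-1,3-dithian-2-yl][(2S,3R)-3-methyl-3-(4-methylpent-3-enyl)oxiran-2-yl]methanol
Conditions: HF·pyridine, pyridine, THF, 0 °C
Reagents that add atoms: none
Why: Buffered HF·pyridine cleaves a triethylsilyl ether much faster than an equally hindered tert-butyldimethylsilyl ether, so only the C6 hydroxyl is freed.

Step 8
Reactants: 14 benzyl diethylphosphonoacetate; 15 (triisopropylsilyloxy)methyl chloride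
Product: 16 benzyl 2-(diethoxyphosphoryl)-3-(triisopropylsilyloxy)propanoate (racemic)
Conditions: NaH, THF, 0 °C → rt (14 in excess)
Reagents that add atoms: none
Why: C-alkylation of a phosphonoacetate carbanion with an alpha-chloro ether, the same reaction type as malonate alkylation with benzyl chloromethyl ether; it brings in C13 already as a silyl ether, and the excess of 14 keeps the product from standing as its anion.

Step 9
Reactants: 16 benzyl 2-(diethoxyphosphoryl)-3-(triisopropylsilyloxy)propanoate
Product: 17 2-(diethoxyphosphoryl)-3-(triisopropylsilyloxy)propanoic acid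
Conditions: H2 (1 atm), Pd/C, EtOAc, rt
Reagents that add atoms: none
Why: Hydrogenolysis of a benzyl ester under neutral conditions; the silyl ether and the phosphonate are untouched and no base is present that could cause beta-elimination.

Step 10
Reactants: 13 (R)-[2-[(1S)-1-(tert-butyldimethylsilyloxy)-3-methylbut-3-enyl]-1,3-dithian-2-yl][(2S,3R)-3-methyl-3-(4-methylpent-3-enyl)oxiran-2-yl]methanol; 17 2-(diethoxyphosphoryl)-3-(triisopropylsilyloxy)propanoic acid
Product: 18 C6 ester of 13 with acid 17 (mixture of epimers at the phosphonate carbon)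
Conditions: DCC, DMAP (cat.), CH2Cl2, 0 °C → rt
Reagents that add atoms: none
Why: Steglich esterification; alpha-phosphono acids acylate hindered secondary alcohols readily because the activated acid can react through its ketene, and the epimeric phosphonate carbon becomes sp2 in step 12.

Step 11
Reactants: 18 C6 ester of 13 with acid 17
Product: 19 [(1R,3S)-3-(tert-butyldimethylsilyloxy)-5-methyl-1-[(2S,3R)-3-methyl-3-(4-methylpent-3-enyl)oxiran-2-yl]-2-oxohex-5-enyl] 2-(diethoxyphosphoryl)-3-(triisopropylsilyloxy)propanoate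
Conditions: PhI(OCOCF3)2, CaCO3, MeCN/H2O, 0 °C
Reagents that add atoms: water O
Why: Oxidative dithioacetal hydrolysis; sulfur is attacked far faster than the olefins, the carbonate buffer protects epoxide and silyl ethers, and the beta,gamma-epoxy ketone is used at once.

Step 12
Reactants: 19 [(1R,3S)-3-(tert-butyldimethylsilyloxy)-5-methyl-1-[(2S,3R)-3-methyl-3-(4-methylpent-3-enyl)oxiran-2-yl]-2-oxohex-5-enyl] 2-(diethoxyphosphoryl)-3-(triisopropylsilyloxy)propanoate
Product: 20 (5S)-4-[(1S)-1-(tert-butyldimethylsilyloxy)-3-methylbut-3-enyl]-5-[(2S,3R)-3-methyl-3-(4-methylpent-3-enyl)oxiran-2-yl]-3-[(triisopropylsilyloxy)methyl]furan-2(5H)-one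
Conditions: LiCl, iPr2NEt, MeCN, 0 °C → rt
Reagents that add atoms: none
Why: Intramolecular Horner–Wadsworth–Emmons olefination under Masamune–Roush conditions; lithium chelation lets the weak amine deprotonate only the phosphonate, which closes the five-membered lactone on the C7 ketone and forms the tetrasubstituted C7=C11 bond, while the base is too weak to enolise the ketone toward C6 (which would open the epoxide) or C8.

Step 13
Reactants: 20 (5S)-4-[(1S)-1-(tert-butyldimethylsilyloxy)-3-methylbut-3-enyl]-5-[(2S,3R)-3-methyl-3-(4-methylpent-3-enyl)oxiran-2-yl]-3-[(triisopropylsilyloxy)methyl]furan-2(5H)-one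
Product: 21 (5S)-4-[(1S)-1-(tert-butyldimethylsilyloxy)-3-oxobutyl]-5-[(2S,3R)-3-methyl-3-(3-oxopropyl)oxiran-2-yl]-3-[(triisopropylsilyloxy)methyl]furan-2(5H)-one
Conditions: O3, CH2Cl2, −78 °C (indicator dye end point); then PPh3, −78 °C → rt
Reagents that add atoms: ozone [O-][O+]=O
Why: Ozonolysis with reductive work-up cleaves the electron-rich trisubstituted and 1,1-disubstituted olefins to the C1 aldehyde and the C10 methyl ketone, while the electron-poor tetrasubstituted butenolide olefin reacts much more slowly.

Step 14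
Reactants: 21 (5S)-4-[(1S)-1-(tert-butyldimethylsilyloxy)-3-oxobutyl]-5-[(2S,3R)-3-methyl-3-(3-oxopropyl)oxiran-2-yl]-3-[(triisopropylsilyloxy)methyl]furan-2(5H)-one
Product: 22 (1S,4R,5S,6S,8S,10R)-8-(tert-butyldimethylsilyloxy)-4,5-epoxy-1,10-dihydroxy-13-(triisopropylsilyloxy)germacr-7(11)-en-12,6-olide
Conditions: SmI2 (samarium diiodide, divalent samarium; 3 equiv, 0.1 M in THF), THF, 0 °C, 21 added by syringe pump to high dilution, no HMPA and no proton source; then aq. NaHCO3
Reagents that add atoms: none
Why: Single-electron transfer from SmI2 to the aldehyde gives a samarium-bound C1 ketyl, which adds to the samarium-coordinated C10 ketone; a second electron gives a cyclic trivalent samarium diolate that is protonated on work-up. The closest known reaction type is the SmI2-mediated intramolecular pinacol coupling of keto aldehydes to medium- and large-ring cis-diols. The ten-membered carbocycle closes by 10-exo-trig addition of the ketyl carbon to the ketone carbonyl inside this chelate, with the planar butenolide and the cis-epoxide acting as turn elements. C1 and C10 form together: their syn relationship (C1 S, C10 R) should follow from the chelate that holds both oxygens on samarium, and the face of the C10 ketone should be chosen by the C8 silyloxy stereocentre next to C9 and by the ring conformation; this second point is not proven. The step needs aldehyde-selective reduction, secured by using SmI2 in THF without HMPA or alcohol, under which conjugated lactones are not reduced. It needs ring closure to beat dimerisation, secured by slow addition at high dilution. It needs the ketyl to avoid the butenolide, whose beta carbon C7 is fully substituted and poorly placed for a seven-membered closure.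

Step 15
Reactants: 22 (1S,4R,5S,6S,8S,10R)-8-(tert-butyldimethylsilyloxy)-4,5-epoxy-1,10-dihydroxy-13-(triisopropylsilyloxy)germacr-7(11)-en-12,6-olide
Product: 24 (1R,4R,5S,6S,8S,10R)-8-(tert-butyldimethylsilyloxy)-1,10:4,5-diepoxy-13-(triisopropylsilyloxy)germacr-7(11)-en-12,6-olide, via C1 mesylate 23 (not isolated)
Conditions: MsCl, Et3N, CH2Cl2, −20 °C; concentrate; K2CO3, MeOH, 0 °C
Reagents that add atoms: none
Why: Selective sulfonylation of the secondary C1 hydroxyl beside the tertiary C10 hydroxyl, then intramolecular Williamson closure (3-exo-tet) by the C10 alkoxide with inversion at C1, so the syn diol gives the trans-epoxide with C1 (R) and C10 (R) unchanged.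

Step 16
Reactants: 24 (1R,4R,5S,6S,8S,10R)-8-(tert-butyldimethylsilyloxy)-1,10:4,5-diepoxy-13-(triisopropylsilyloxy)germacr-7(11)-en-12,6-olide
Product: 25 (1R,4R,5S,6S,8S,10R)-1,10:4,5-diepoxy-8,13-dihydroxygermacr-7(11)-en-12,6-olide
Conditions: HF·pyridine, pyridine, THF, 0 °C → rt
Reagents that add atoms: none
Why: Fluoride-driven cleavage of both silyl ethers with pyridine-buffered HF·pyridine, conditions under which trisubstituted epoxides and butenolides are known to survive.

Step 17
Reactants: 25 (1R,4R,5S,6S,8S,10R)-1,10:4,5-diepoxy-8,13-dihydroxygermacr-7(11)-en-12,6-olide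
Product: 26 (1R,4R,5S,6S,8S,10R)-13-acetoxy-1,10:4,5-diepoxy-8-hydroxygermacr-7(11)-en-12,6-olide
Conditions: Ac2O (1 equiv), 2,4,6-collidine, CH2Cl2, −20 → 0 °C
Reagents that add atoms: acetic anhydride CC(=O)OC(C)=O
Why: The unhindered primary allylic C13 hydroxyl is acylated much faster than the secondary C8 hydroxyl on the ring, so one equivalent of anhydride with a weak base should give the mono-acetate.

Step 18
Reactants: 27 methyl (2S)-2-methyloxirane-2-carboxylate
Product: 28 potassium (2S)-2-methyloxirane-2-carboxylate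
Conditions: KOH (1 equiv), MeOH, 0 °C; evaporate
Reagents that add atoms: potassium hydroxide [K+].[OH-]
Why: Saponification of a glycidic ester with one equivalent of hydroxide, as in Darzens glycidic ester chemistry; the quaternary alpha carbon cannot epimerise and the salt is isolated without acidification.

Step 19
Reactants: 26 (1R,4R,5S,6S,8S,10R)-13-acetoxy-1,10:4,5-diepoxy-8-hydroxygermacr-7(11)-en-12,6-olide; 28 potassium (2S)-2-methyloxirane-2-carboxylate
Product: 30 (1R,4R,5S,6S,8S,10R)-13-acetoxy-1,10:4,5-diepoxy-8-[(2S)-2-methyloxirane-2-carbonyloxy]germacr-7(11)-en-12,6-olide, via mixed anhydride 29 (not isolated)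
Conditions: 28, 2,4,6-trichlorobenzoyl chloride, THF, rt; then 26, DMAP, toluene, rt
Reagents that add atoms: none
Why: Yamaguchi esterification; the carboxylate forms the mixed anhydride and DMAP transfers the hindered, non-enolisable acyl group to the secondary C8 hydroxyl, with no stereocentre touched and a base too weak to deprotonate C6.

## Compound list

1 | nerol, (2Z)-3,7-dimethylocta-2,6-dien-1-ol | CC(C)=CCC/C(C)=C\CO | starting material
2 | (2S,3R)-2,3-epoxynerol, [(2S,3R)-3-methyl-3-(4-methylpent-3-enyl)oxiran-2-yl]methanol | CC(C)=CCC[C@@]1(C)O[C@H]1CO | intermediate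
3 | (2R,3R)-3-methyl-3-(4-methylpent-3-enyl)oxirane-2-carbaldehyde | CC(C)=CCC[C@@]1(C)O[C@H]1C=O | intermediate
4 | ethyl 1,3-dithiane-2-carboxylate | CCOC(=O)C1SCCCS1 | starting material
5 | lithium enolate of 4, lithium (1,3-dithian-2-ylidene)(ethoxy)methanolate | CCOC(O[Li])=C1SCCCS1 | intermediate
6 | lithium aldolate, ethyl 2-[(R)-lithiooxy[(2S,3R)-3-methyl-3-(4-methylpent-3-enyl)oxiran-2-yl]methyl]-1,3-dithiane-2-carboxylate | CC(C)=CCC[C@@]1(C)O[C@H]1[C@H](C2(SCCCS2)C(=O)OCC)O[Li] | intermediate
7 | ethyl 2-[(R)-[(2S,3R)-3-methyl-3-(4-methylpent-3-enyl)oxiran-2-yl](triethylsilyloxy)methyl]-1,3-dithiane-2-carboxylate | CC(C)=CCC[C@@]1(C)O[C@H]1[C@H](C2(SCCCS2)C(=O)OCC)O[Si](CC)(CC)CC | intermediate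
8 | 2-[(R)-[(2S,3R)-3-methyl-3-(4-methylpent-3-enyl)oxiran-2-yl](triethylsilyloxy)methyl]-1,3-dithiane-2-carbaldehyde | CC(C)=CCC[C@@]1(C)O[C@H]1[C@H](C2(SCCCS2)C=O)O[Si](CC)(CC)CC | intermediate
9 | 2-methylallylmagnesium chloride | CC(=C)C[Mg]Cl | starting material
10 | B-(2-methylallyl)diisopinocampheylborane, (+)-alpha-pinene series | CC(=C)CB([C@H]1[C@H](C)[C@H]2C[C@@H](C1)C2(C)C)[C@H]1[C@H](C)[C@H]2C[C@@H](C1)C2(C)C | intermediate
11 | (1S)-3-methyl-1-[2-[(R)-[(2S,3R)-3-methyl-3-(4-methylpent-3-enyl)oxiran-2-yl](triethylsilyloxy)methyl]-1,3-dithian-2-yl]but-3-en-1-ol | CC(C)=CCC[C@@]1(C)O[C@H]1[C@H](C2(SCCCS2)[C@@H](O)CC(C)=C)O[Si](CC)(CC)CC | intermediate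
12 | tert-butyldimethylsilyl ether of 11 (C6 OSiEt3, C8 OSiMe2tBu; 4R,5S,6R,8S) | CC(C)=CCC[C@@]1(C)O[C@H]1[C@H](C2(SCCCS2)[C@@H](O[Si](C)(C)C(C)(C)C)CC(C)=C)O[Si](CC)(CC)CC | intermediate
13 | (R)-[2-[(1S)-1-(tert-butyldimethylsilyloxy)-3-methylbut-3-enyl]-1,3-dithian-2-yl][(2S,3R)-3-methyl-3-(4-methylpent-3-enyl)oxiran-2-yl]methanol | CC(C)=CCC[C@@]1(C)O[C@H]1[C@H](C2(SCCCS2)[C@@H](O[Si](C)(C)C(C)(C)C)CC(C)=C)O | intermediate
14 | benzyl diethylphosphonoacetate | CCOP(=O)(CC(=O)OCc1ccccc1)OCC | starting material
15 | (triisopropylsilyloxy)methyl chloride | CC(C)[Si](OCCl)(C(C)C)C(C)C | starting material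
16 | benzyl 2-(diethoxyphosphoryl)-3-(triisopropylsilyloxy)propanoate (racemic) | CCOP(=O)(OCC)C(CO[Si](C(C)C)(C(C)C)C(C)C)C(=O)OCc1ccccc1 | intermediate
17 | 2-(diethoxyphosphoryl)-3-(triisopropylsilyloxy)propanoic acid (racemic) | CCOP(=O)(OCC)C(CO[Si](C(C)C)(C(C)C)C(C)C)C(O)=O | intermediate
18 | (R)-[2-[(1S)-1-(tert-butyldimethylsilyloxy)-3-methylbut-3-enyl]-1,3-dithian-2-yl][(2S,3R)-3-methyl-3-(4-methylpent-3-enyl)oxiran-2-yl]methyl 2-(diethoxyphosphoryl)-3-(triisopropylsilyloxy)propanoate (epimers at the phosphonate carbon) | CC(C)=CCC[C@@]1(C)O[C@H]1[C@H](C2(SCCCS2)[C@@H](O[Si](C)(C)C(C)(C)C)CC(C)=C)OC(=O)C(CO[Si](C(C)C)(C(C)C)C(C)C)P(=O)(OCC)OCC | intermediate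
19 | [(1R,3S)-3-(tert-butyldimethylsilyloxy)-5-methyl-1-[(2S,3R)-3-methyl-3-(4-methylpent-3-enyl)oxiran-2-yl]-2-oxohex-5-enyl] 2-(diethoxyphosphoryl)-3-(triisopropylsilyloxy)propanoate | CC(C)=CCC[C@@]1(C)O[C@H]1[C@H](C(=O)[C@@H](O[Si](C)(C)C(C)(C)C)CC(C)=C)OC(=O)C(CO[Si](C(C)C)(C(C)C)C(C)C)P(=O)(OCC)OCC | intermediate
20 | (5S)-4-[(1S)-1-(tert-butyldimethylsilyloxy)-3-methylbut-3-enyl]-5-[(2S,3R)-3-methyl-3-(4-methylpent-3-enyl)oxiran-2-yl]-3-[(triisopropylsilyloxy)methyl]furan-2(5H)-one | CC(C)[Si](C(C)C)(C(C)C)OCC1=C([C@@H](O[Si](C)(C)C(C)(C)C)CC(C)=C)[C@@H]([C@@H]2O[C@]2(C)CCC=C(C)C)OC1=O | intermediate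
21 | (5S)-4-[(1S)-1-(tert-butyldimethylsilyloxy)-3-oxobutyl]-5-[(2S,3R)-3-methyl-3-(3-oxopropyl)oxiran-2-yl]-3-[(triisopropylsilyloxy)methyl]furan-2(5H)-one (1,10-seco keto aldehyde) | CC(C)[Si](C(C)C)(C(C)C)OCC1=C([C@@H](O[Si](C)(C)C(C)(C)C)CC(C)=O)[C@@H]([C@@H]2O[C@]2(C)CCC=O)OC1=O | intermediate
22 | (1S,4R,5S,6S,8S,10R)-8-(tert-butyldimethylsilyloxy)-4,5-epoxy-1,10-dihydroxy-13-(triisopropylsilyloxy)germacr-7(11)-en-12,6-olide | CC(C)[Si](C(C)C)(C(C)C)OCC1=C2[C@@H](O[Si](C)(C)C(C)(C)C)C[C@@](C)(O)[C@@H](O)CC[C@@]3(C)O[C@H]3[C@H]2OC1=O | intermediate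
23 | C1 methanesulfonate of 22 (1S,4R,5S,6S,8S,10R) | CC(C)[Si](C(C)C)(C(C)C)OCC1=C2[C@@H](O[Si](C)(C)C(C)(C)C)C[C@@](C)(O)[C@@H](OS(C)(=O)=O)CC[C@@]3(C)O[C@H]3[C@H]2OC1=O | intermediate
24 | (1R,4R,5S,6S,8S,10R)-8-(tert-butyldimethylsilyloxy)-1,10:4,5-diepoxy-13-(triisopropylsilyloxy)germacr-7(11)-en-12,6-olide | CC(C)[Si](C(C)C)(C(C)C)OCC1=C2[C@@H](O[Si](C)(C)C(C)(C)C)C[C@@]3(C)O[C@@H]3CC[C@@]3(C)O[C@H]3[C@H]2OC1=O | intermediate
25 | (1R,4R,5S,6S,8S,10R)-1,10:4,5-diepoxy-8,13-dihydroxygermacr-7(11)-en-12,6-olide | OCC1=C2[C@@H](O)C[C@@]3(C)O[C@@H]3CC[C@@]3(C)O[C@H]3[C@H]2OC1=O | intermediate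
26 | (1R,4R,5S,6S,8S,10R)-13-acetoxy-1,10:4,5-diepoxy-8-hydroxygermacr-7(11)-en-12,6-olide | CC(=O)OCC1=C2[C@@H](O)C[C@@]3(C)O[C@@H]3CC[C@@]3(C)O[C@H]3[C@H]2OC1=O | intermediate
27 | methyl (2S)-2-methyloxirane-2-carboxylate | COC(=O)[C@]1(C)CO1 | starting material
28 | potassium (2S)-2-methyloxirane-2-carboxylate | [K+].[O-]C(=O)[C@]1(C)CO1 | intermediate
29 | (2S)-2-methyloxirane-2-carboxylic 2,4,6-trichlorobenzoic anhydride | O=C(OC(=O)[C@]1(C)CO1)c1c(Cl)cc(Cl)cc1Cl | intermediate
30 | (1R,4R,5S,6S,8S,10R)-13-acetoxy-1,10:4,5-diepoxy-8-[(2S)-2-methyloxirane-2-carbonyloxy]germacr-7(11)-en-12,6-olide | CC(=O)OCC1=C2[C@@H](OC(=O)[C@]3(C)CO3)C[C@@]3(C)O[C@@H]3CC[C@@]3(C)O[C@H]3[C@H]2OC1=O | target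

## Step count and risks

Total: 19 steps. Longest linear sequence: 16 steps (steps 1–7, 10–17 and 19, from nerol).

**Step 14 (key step).** Most likely failure: loss of the syn relationship. Closing a strained ten-membered ring may force the ketyl to add through an open, non-chelated arrangement, so the anti diol forms, and the C8 stereocentre may not choose the ketone face. Fallback, from 21 back to 24: the pinacol is run without demand on the diol configuration and the anti-1,10-diol F1 (either of its two forms) is taken on. 1,1'-Thiocarbonyldiimidazole converts it to the cyclic thionocarbonate F2. Corey–Winter syn-elimination with 1,3-dimethyl-2-phenyl-1,3,2-diazaphospholidine gives the (E)-1(10)-olefin F3; both anti diols converge on this olefin. Epoxidation with mCPBA, expected on the outer face of the ring as with other (E)-1(10)-germacranolides, returns to 24.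

**Step 3.** Most likely failure: poor facial selectivity, or reversal of the aldol through the stabilised enolate before silylation. Fallback, from 3 and 4 back to 7: the aldolate is quenched with acid to the hydroxy ester of mixed C6 configuration, drawn as its 6S epimer F4. Swern oxidation gives the epoxy ketone F5. Zn(BH4)2 reduces it under chelation between the ketone and epoxide oxygens, with hydride entering past the C5 hydrogen, to the 6R alcohol F6. Silylation with Et3SiOTf gives 7.

**Step 5.** Most likely failure: slow or poorly face-selective allyl transfer to a neopentyl-type aldehyde flanked by two sulfur atoms. Fallback, from 8 back to 11: 9 is added without a chiral controller, giving 11 together with its 8R epimer F7. Swern oxidation of the mixture gives ketone F8. Reduction with catecholborane and (R)-2-methyl-CBS-oxazaborolidine, the quaternary dithiane carbon acting as the large group, gives 11.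

**Step 12.** Most likely failure: loss of triisopropylsilanolate from the phosphonate carbanion (E1cB) before it reaches the ketone. Fallback, from 13 back to 20: 13 is esterified with bromo(diethoxyphosphoryl)acetic acid (DCC) to the bromophosphonoacetate F9. The dithiane is removed as in step 11 to give ketone F10. Olefination as in step 12 gives the alpha-bromobutenolide F11. Stille coupling with (tributylstannyl)methanol and Pd(PPh3)4 (zerovalent palladium) gives the hydroxymethyl butenolide F12. Silylation with triisopropylsilyl chloride and imidazole gives 20.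

**Step 15.** Most likely failure: deprotonation at C6 (the gamma position of the butenolide) by carbonate in methanol, with eliminative opening of the 4,5-epoxide, or methanolysis of the lactone. Fallback, from 22 back to 24: Mitsunobu-type cyclodehydration of the diol (PPh3, diisopropyl azodicarboxylate, toluene) under neutral conditions. The secondary C1 oxygen is activated on phosphorus and displaced by the C10 hydroxyl with the same inversion. No new compound is made.

## Further compounds

F1 | step 14 | anti-1,10-diol, (1R,4R,5S,6S,8S,10R) C1 epimer of 22 | CC(C)[Si](C(C)C)(C(C)C)OCC1=C2[C@@H](O[Si](C)(C)C(C)(C)C)C[C@@](C)(O)[C@H](O)CC[C@@]3(C)O[C@H]3[C@H]2OC1=O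
F2 | step 14 | cyclic 1,10-thionocarbonate of F1 | CC(C)[Si](C(C)C)(C(C)C)OCC1=C2[C@@H](O[Si](C)(C)C(C)(C)C)C[C@@]4(C)OC(=S)O[C@@H]4CC[C@@]3(C)O[C@H]3[C@H]2OC1=O
F3 | step 14 | (1(10)E,4R,5S,6S,8S)-8-(tert-butyldimethylsilyloxy)-4,5-epoxy-13-(triisopropylsilyloxy)germacra-1(10),7(11)-dien-12,6-olide | CC(C)[Si](C(C)C)(C(C)C)OCC1=C2[C@@H](O[Si](C)(C)C(C)(C)C)C/C(C)=C/CC[C@@]3(C)O[C@H]3[C@H]2OC1=O
F4 | step 3 | ethyl 2-[(S)-hydroxy[(2S,3R)-3-methyl-3-(4-methylpent-3-enyl)oxiran-2-yl]methyl]-1,3-dithiane-2-carboxylate (C6 epimer) | CC(C)=CCC[C@@]1(C)O[C@H]1[C@@H](C2(SCCCS2)C(=O)OCC)O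
F5 | step 3 | ethyl 2-[(2R,3R)-3-methyl-3-(4-methylpent-3-enyl)oxirane-2-carbonyl]-1,3-dithiane-2-carboxylate | CC(C)=CCC[C@@]1(C)O[C@H]1C(=O)C2(SCCCS2)C(=O)OCC
F6 | step 3 | ethyl 2-[(R)-hydroxy[(2S,3R)-3-methyl-3-(4-methylpent-3-enyl)oxiran-2-yl]methyl]-1,3-dithiane-2-carboxylate | CC(C)=CCC[C@@]1(C)O[C@H]1[C@H](C2(SCCCS2)C(=O)OCC)O
F7 | step 5 | (1R)-3-methyl-1-[2-[(R)-[(2S,3R)-3-methyl-3-(4-methylpent-3-enyl)oxiran-2-yl](triethylsilyloxy)methyl]-1,3-dithian-2-yl]but-3-en-1-ol (C8 epimer of 11) | CC(C)=CCC[C@@]1(C)O[C@H]1[C@H](C2(SCCCS2)[C@H](O)CC(C)=C)O[Si](CC)(CC)CC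
F8 | step 5 | 3-methyl-1-[2-[(R)-[(2S,3R)-3-methyl-3-(4-methylpent-3-enyl)oxiran-2-yl](triethylsilyloxy)methyl]-1,3-dithian-2-yl]but-3-en-1-one | CC(C)=CCC[C@@]1(C)O[C@H]1[C@H](C2(SCCCS2)C(=O)CC(C)=C)O[Si](CC)(CC)CC
F9 | step 12 | bromo(diethoxyphosphoryl)acetate of 13 at the C6 oxygen | CC(C)=CCC[C@@]1(C)O[C@H]1[C@H](C2(SCCCS2)[C@@H](O[Si](C)(C)C(C)(C)C)CC(C)=C)OC(=O)C(Br)P(=O)(OCC)OCC
F10 | step 12 | C7 ketone from F9, [(1R,3S)-3-(tert-butyldimethylsilyloxy)-5-methyl-1-[(2S,3R)-3-methyl-3-(4-methylpent-3-enyl)oxiran-2-yl]-2-oxohex-5-enyl] bromo(diethoxyphosphoryl)acetate | CC(C)=CCC[C@@]1(C)O[C@H]1[C@H](C(=O)[C@@H](O[Si](C)(C)C(C)(C)C)CC(C)=C)OC(=O)C(Br)P(=O)(OCC)OCC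
F11 | step 12 | (5S)-3-bromo-4-[(1S)-1-(tert-butyldimethylsilyloxy)-3-methylbut-3-enyl]-5-[(2S,3R)-3-methyl-3-(4-methylpent-3-enyl)oxiran-2-yl]furan-2(5H)-one | BrC1=C([C@@H](O[Si](C)(C)C(C)(C)C)CC(C)=C)[C@@H]([C@@H]2O[C@]2(C)CCC=C(C)C)OC1=O
F12 | step 12 | (5S)-4-[(1S)-1-(tert-butyldimethylsilyloxy)-3-methylbut-3-enyl]-3-(hydroxymethyl)-5-[(2S,3R)-3-methyl-3-(4-methylpent-3-enyl)oxiran-2-yl]furan-2(5H)-one | OCC1=C([C@@H](O[Si](C)(C)C(C)(C)C)CC(C)=C)[C@@H]([C@@H]2O[C@]2(C)CCC=C(C)C)OC1=O
F0 | step 15 | none | none
A1 | alternative 1 | 1(10)E,4Z,7E-cyclodecatriene with the 2,2-dimethyl-1,3-dioxan-5-yl triethylsilyl ether on C7 | CC[Si](CC)(CC)OC1(COC(C)(C)OC1)/C2=C/C/C(C)=C/CC/C(C)=C\C2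
A2 | alternative 1 | isoprene | C=CC(C)=C
A3 | alternative 1 | 5-ethynyl-2,2-dimethyl-5-(triethylsilyloxy)-1,3-dioxane | CC[Si](CC)(CC)OC1(C#C)COC(C)(C)OC1
A4 | alternative 2 | 6-hydroxy-7-isopropenylgermacra-1(10)E,4Z-diene, C8 tert-butyldimethylsilyl ether | CC(=C)[C@@H]1[C@@H](O[Si](C)(C)C(C)(C)C)C/C(C)=C/CC/C(C)=C\[C@H]1O
A5 | alternative 2 | thirteen-membered cyclic diallyl ether (oxygen between C6 and C13; 4Z, 1(10)E, 7(11)E; C8 tert-butyldimethylsilyl ether) | C1OC/C=C(C)\CC/C=C(C)/C[C@H](O[Si](C)(C)C(C)(C)C)/C=C1\C
A6 | alternative 3 | (1(10)E,4R,5S,6S,8S)-8,13-bis(tert-butyldimethylsilyloxy)-4,5-epoxygermacra-1(10),7(11)-dien-12,6-olide | CC(C)(C)[Si](C)(C)OCC1=C2[C@@H](O[Si](C)(C)C(C)(C)C)C/C(C)=C/CC[C@@]3(C)O[C@H]3[C@H]2OC1=O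
A7 | alternative 3 | yne-aldehyde with C6 aldehyde, cis-4,5-epoxide, 1(10)E olefin, C8 silyl ether and C7≡C11 alkyne bearing the C13 silyl ether | O=C[C@@H]1O[C@]1(C)CC/C=C(C)/C[C@H](O[Si](C)(C)C(C)(C)C)C#CCO[Si](C)(C)C(C)(C)C
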